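## The problem

The target is an achiral isoflavone. Ring A (C4a–C8a) is a phloroglucinol unit with hydroxyls at C5 and C7 and a 3-hydroxy-3-methylbutyl chain at C6; ring C is the pyranone; ring B, joined through C1' to C3, is a resorcinol with a prenyl group at C3' between its two hydroxyls. With no stereocentre, nothing has to be controlled in space; the difficulties are regiochemical and chemoselective. On ring A the chain must stand at C6 and not at C8. This is the same as deciding which of the two oxygens ortho to the acyl carbon becomes O1, and in an acylphloroglucinol these two oxygens are almost indistinguishable. On ring B a carbon substituent has to enter the hindered C3' position between two oxygens. The prenyl alkene and the tertiary alcohol are precursors of the same kind of tertiary carbocation, and each has a phenol in reach that would trap it as a 2,2-dimethylchroman, so strong acid is excluded at the end; the alkene also forbids hydrogenolysis and electrophilic oxidants once it is present, and ring C opens at C2 in hot alkali. The feature that makes the key step possible is that C3 carries ring B through C1' directly beside the C4 carbonyl, while C2 is a CH at the aldehyde oxidation level bonded to O1. This is the arrangement left when the electron-rich aryl group of a chalcone shifts from the β- to the α-carbon under oxidation, the β-carbon emerging as an acetal that the ring A hydroxyl can capture.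

## Retrosynthesis

**21 ⇒ 20.** The four phenolic O–H bonds are traced back to methoxymethyl (MOM) acetals in 20. Among common phenol protecting groups, the MOM ether is the one that withstands butyllithium, Grignard reagent, hydroxide, hydrogenation and palladium coupling, yet leaves without hydrogen or a hard Lewis acid. Benzyl ethers would cost the prenyl alkene on removal; methyl ethers would need boron halides. The forward reaction must cleave four acetals faster than either tertiary cation can form.

**20 ⇒ 18 + 19.** The bond between C3' and the prenyl CH2 is cut, giving aryl bromide 18 and stannane 19. The neighbouring choice, carrying the prenyl group through the whole route, fails at the key step, because a trisubstituted alkene is an excellent substrate for oxythallation. Bromine is inert to trivalent thallium and to aldol base, and it marks C3' without ambiguity. The forward reaction is a Stille coupling at a bromide flanked by two acetal oxygens, with transfer of the allylic group through its CH2 end.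

**18 ⇒ 16 (via 17).** O1–C2 and C3–C1' are cut and C1' is reconnected to C2, which turns the isoflavone into 2'-hydroxychalcone 16; the stage in between is the dimethyl acetal 17. A deoxybenzoin route would need a Friedel–Crafts acylation that the acetals do not survive. A cross-coupling at C3 of a halochromone would need a separate ring closure and a second organometallic partner. Here the C3–C1' bond costs nothing beyond the oxidant, because ring B already sits one carbon away. The precursor is simpler by one ring and divides into two benzene derivatives. The forward reaction asks for a good migrating group (ring B has oxygen ortho and para to C1'), a single free hydroxyl on ring A, and no other oxidisable site.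

**16 ⇒ 11 + 15.** The Cα=Cβ bond is cut to acetophenone 11 and aldehyde 15. This is the obvious Claisen–Schmidt disconnection; it asks only that the aldehyde cannot enolise and that the acetals tolerate hydroxide.

**15 ⇒ 14 ⇒ 12.** The acetals are removed and the C–CHO bond is cut, leading to 2-bromoresorcinol 12 through iminium salt 13. Formylation is placed before protection: on the bis-acetal the only formylation available would be lithiation, which would exchange the bromine. In 12 the positions C4 and C6 are equivalent and C2 is blocked, so one aldehyde results.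

**11 ⇒ 10 ⇒ 9 ⇒ 8.** The acetyl group is taken off ring A, leading to phenol 8. Phenol 8 has a mirror plane through C1 and C4, so its two ortho carbons are the same; any ortho-acylation gives the pattern in which the free hydroxyl (future O1) has H on its other side (future C8). The C6/C8 question therefore never arises. Direct Friedel–Crafts acetylation is excluded by the acetals, so the acetyl group is assembled in three mild operations: magnesium-mediated ortho-formylation (9), methyl Grignard addition (10) and benzylic oxidation (11).

**8 ⇒ 7 ⇒ 5 + 6.** The aryl–alkyl bond is cut at the alkyne oxidation level, giving iodide 5 and 2-methylbut-3-yn-2-ol 6, which supplies all five chain carbons with the tertiary alcohol in place. Prenylation followed by hydration would be no shorter and would add a Markovnikov hydration. Hydrogenation of 7 saturates the triple bond and removes the benzyl group in one operation.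

**5 ⇒ 3 ⇒ 2 ⇒ 1.** The C–I bond is cut through aryllithium 4, formed at the carbon between the two MOM ethers of 3. Compound 3 comes from phloroglucinol 1 by monobenzylation (2) and acetal formation. The benzyl ether distinguishes the oxygen para to the future chain from the two that flank it.

## Roads not taken

**Alternative 1:** Ring A would be made last. The cut runs through C4a–C5, C5–C6, C7–C8 and C8–C8a and leads to diazo ketone A1, a 4-pyranone that already carries ring B, and to the ynol silyl ether A2, which holds the C6 chain. In the forward direction (Danheiser benzannulation), Wolff rearrangement of A1 moves the pyranone carbon from the carbonyl to the diazo carbon (C8–C8a). The ketene so formed takes up A2 by [2+2] addition (C5–C6, C7–C8), the four-membered ring opens, and six-electron closure onto the pyranone CH (C4a–C5) with tautomerisation gives phenol A3.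
- Merits: the pattern of ring A is fixed by mechanism. C5 emerges as the free chelated hydroxyl, C7 as a silyl ether and C6 with the alkyne substituent. No symmetric intermediate is needed, the prenyl group is present from the start, no thallium is used and no coupling at a hindered carbon is required. In these respects this road is cleaner than the chosen one.
- Weak points: A1 must already contain the C3–C1' bond, so the central bond of the isoflavone is only moved into the preparation of a starting material. 4-Pyranones rearrange under the ultraviolet light normally used for the Wolff step, and in the thermal variant the ketene has to find A2 before it finds the prenyl alkene or a second molecule of A1. A2 needs an ester-to-ynolate homologation of its own.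
- Comparison: A1 and A2 together should take more steps than the whole chosen route. Against the regiochemical elegance, the chosen plan reaches the same certainty through the mirror symmetry of phenol 8 with ordinary reagents, and obtains C3–C1' as part of the oxidation.

**Alternative 2:** Ring C would be closed onto ring A at the aryne level. The cut is O1–C8a and C4–C4a; the fragments are silylaryl triflate A4 and the enol form of the α-formyl arylacetate of ring B, A5. Fluoride would strip the silyl and triflate groups of A4 to expose a strained triple bond between C4a and C8a. The enol oxygen of A5 should add at C8a, the carbon remote from the C5 acetal oxygen, and the aryl anion left at C4a should attack the ester to give A6.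
- Merits: this is the most convergent road. Both halves arrive complete, with the prenyl group and the protected tertiary alcohol in place; no oxidant and no transition metal are needed; the inductive effect of the C5 oxygen sets the ring A regiochemistry; the endgame is one deprotection. If the union worked, it would be shorter after the fragments than the chosen plan.
- Weak points: A4 is a hexasubstituted benzene whose preparation from phenol 8 adds ortho-silylation and triflation, so ring A becomes more expensive. A5 is an ambident β-dicarbonyl nucleophile, and arynes usually bond to the carbon of such enolates and then insert into the C–C bond, which would give an ortho-acylated arylacetate and no chromone. Addition through oxygen followed by acyl capture is established for salicylates but not for acyclic formyl esters, so the key step is an extrapolation. The base-sensitive C2 of the product is also exposed to fluoride.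
- Comparison: the chosen plan sets against the higher convergence that each of its bond-forming events is known on this substrate class, and that the site of ring closure is dictated by the only free hydroxyl.

**Alternative 3:** Ring B would be made last on a finished chromone. The cut runs through C1'–C2', C2'–C3', C4'–C5' and C5'–C6'; the fragments are diazo ketone A7, a 3-vinylchromone, and the prenyl-substituted ynol silyl ether A8. Wolff rearrangement (C5'–C6'), [2+2] capture of A8 (C2'–C3', C4'–C5'), ring opening and six-electron closure (C1'–C2') would give A9, with the prenyl group at C3' between a free hydroxyl and a silyl ether.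
- Merits: the prenyl group is placed between the two oxygens by construction, so no coupling at a hindered bromide is needed. This is the point where the chosen plan is weakest (step 13), and here this road is the better answer. No thallium is used.
- Weak points: the ring A problem is untouched, since A7 still has to be made from acetophenone 11 by formylative ring closure, olefination and diazo ketone formation, five or more further steps. The ketene derived from A7 is conjugated with the chromone C2=C3 bond and can close onto C2 by itself in a six-electron process, bypassing A8. A8 is a skipped enyne with a doubly activated CH2 and is prone to isomerise under the strongly basic conditions used to make ynol ethers. The product needs two modes of deprotection.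
- Comparison: more steps and a key step with a built-in competitor are paid for certainty at C3'. The chosen plan obtains that certainty from 2-bromoresorcinol 12, in which the halogen already sits between the two oxygens.

Key step: step 12

Remark on the chemistry: the target has no stereocentre. The two stereocentres that appear on the way (the carbinol carbon of 10 and C2 of acetal 17) are formed as racemates and are removed in the next operation.

## Steps

Step 1
Reactants: 1 phloroglucinol (benzene-1,3,5-triol)
Product: 2 5-(benzyloxy)benzene-1,3-diol
Conditions: BnBr (0.35 equiv), K2CO3 (0.4 equiv), DMF, rt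
Reagents that add atoms: benzyl bromide, BrCc1ccccc1
Why: Williamson etherification under statistical control; with the triol in excess the mono-ether should dominate, the carbonate/DMF medium favours O- over C-alkylation, and unreacted 1 is removed by aqueous extraction.

Step 2
Reactants: 2 5-(benzyloxy)benzene-1,3-diol
Product: 3 1-(benzyloxy)-3,5-bis(methoxymethoxy)benzene
Conditions: NaH, MOMCl, DMF, 0 °C to rt
Reagents that add atoms: chloromethyl methyl ether, COCCl
Why: Williamson-type O-alkylation of both phenoxides by the chloromethyl ether (acetal formation); the benzyl ether is inert.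

Step 3
Reactants: 3 1-(benzyloxy)-3,5-bis(methoxymethoxy)benzene
Product: 5 5-(benzyloxy)-2-iodo-1,3-bis(methoxymethoxy)benzene, via aryllithium 4 (not isolated)
Conditions: n-BuLi (0.95 equiv), THF, 0 °C; then I2, −78 °C to rt
Reagents that add atoms: iodine, II
Why: Directed ortho-metalation; the two MOM ethers chelate lithium cooperatively, so deprotonation should occur at the carbon between them and not beside the weaker benzyloxy director, and the slight deficit of base lets a misplaced aryllithium equilibrate to 4 before iodinolysis.

Step 4
Reactants: 5 5-(benzyloxy)-2-iodo-1,3-bis(methoxymethoxy)benzene; 6 2-methylbut-3-yn-2-ol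
Product: 7 4-[4-(benzyloxy)-2,6-bis(methoxymethoxy)phenyl]-2-methylbut-3-yn-2-ol
Conditions: PdCl2(PPh3)2 (5 mol %), CuI (10 mol %), Et3N, DMF, 70 °C
Reagents that add atoms: none
Why: Sonogashira coupling; aryl iodides with two ortho alkoxy groups are slow but competent partners at this temperature, and the free tertiary propargylic alcohol needs no protection.

Step 5
Reactants: 7 4-[4-(benzyloxy)-2,6-bis(methoxymethoxy)phenyl]-2-methylbut-3-yn-2-ol
Product: 8 4-(3-hydroxy-3-methylbutyl)-3,5-bis(methoxymethoxy)phenol
Conditions: H2 (1 atm), 10% Pd/C, EtOAc, rt
Reagents that add atoms: none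
Why: Heterogeneous hydrogenation saturates the alkyne and hydrogenolyses the benzyl ether in one operation; the tertiary alcohol and the aryl MOM ethers are stable in neutral ethyl acetate, and the product has a mirror plane through C1 and C4.

Step 6
Reactants: 8 4-(3-hydroxy-3-methylbutyl)-3,5-bis(methoxymethoxy)phenol
Product: 9 2-hydroxy-5-(3-hydroxy-3-methylbutyl)-4,6-bis(methoxymethoxy)benzaldehyde
Conditions: MgCl2, Et3N, (CH2O)n, MeCN, reflux
Reagents that add atoms: paraformaldehyde (formaldehyde), C=O
Why: Magnesium-mediated ortho-formylation of a phenol (Casnati–Skattebøl reaction); the magnesium phenoxide delivers formaldehyde to the ortho carbon and a second equivalent oxidises the hydroxymethyl group, and since both ortho carbons of 8 are equivalent a single aldehyde should form.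

Step 7
Reactants: 9 2-hydroxy-5-(3-hydroxy-3-methylbutyl)-4,6-bis(methoxymethoxy)benzaldehyde
Product: 10 2-(1-hydroxyethyl)-4-(3-hydroxy-3-methylbutyl)-3,5-bis(methoxymethoxy)phenol (racemic)
Conditions: MeMgBr (4 equiv), THF, 0 °C to rt; then aq. NH4Cl
Reagents that add atoms: methylmagnesium bromide, C[Mg]Br
Why: Grignard addition to the aldehyde after the first two equivalents have deprotonated the phenol and the tertiary alcohol; the new carbinol centre is racemic and is removed in step 8.

Step 8
Reactants: 10 2-(1-hydroxyethyl)-4-(3-hydroxy-3-methylbutyl)-3,5-bis(methoxymethoxy)phenol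
Product: 11 1-[2-hydroxy-5-(3-hydroxy-3-methylbutyl)-4,6-bis(methoxymethoxy)phenyl]ethanone
Conditions: MnO2 (activated, excess), CH2Cl2, rt
Reagents that add atoms: none
Why: Benzylic alcohol oxidation with activated MnO2; the tertiary alcohol cannot be oxidised and the ketone is stabilised by the hydrogen bond from the ortho hydroxyl.

Step 9
Reactants: 12 2-bromoresorcinol (2-bromobenzene-1,3-diol)
Product: 14 3-bromo-2,4-dihydroxybenzaldehyde, via iminium chloride 13 (not isolated)
Conditions: POCl3, DMF, MeCN, 0 °C to rt; then H2O, 50 °C
Reagents that add atoms: N,N-dimethylformamide, CN(C)C=O; water, O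
Why: Vilsmeier–Haack formylation of a resorcinol; C4 and C6 of 12 are equivalent and each is ortho to one hydroxyl and para to the other, C2 is blocked by bromine, and hydrolysis of 13 releases the aldehyde.

Step 10
Reactants: 14 3-bromo-2,4-dihydroxybenzaldehyde
Product: 15 3-bromo-2,4-bis(methoxymethoxy)benzaldehyde
Conditions: MOMCl, K2CO3, acetone, 50 °C
Reagents that add atoms: chloromethyl methyl ether, COCCl
Why: Williamson-type acetalisation of both phenols; on warming the carbonate is strong enough for the chelated, bromine-flanked C2 hydroxyl.

Step 11
Reactants: 11 1-[2-hydroxy-5-(3-hydroxy-3-methylbutyl)-4,6-bis(methoxymethoxy)phenyl]ethanone; 15 3-bromo-2,4-bis(methoxymethoxy)benzaldehyde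
Product: 16 (E)-3-[3-bromo-2,4-bis(methoxymethoxy)phenyl]-1-[2-hydroxy-5-(3-hydroxy-3-methylbutyl)-4,6-bis(methoxymethoxy)phenyl]prop-2-en-1-one
Conditions: KOH, EtOH/H2O, rt
Reagents that add atoms: none
Why: Claisen–Schmidt condensation; the methyl ketone enolate adds to the non-enolisable aldehyde and E1cB dehydration gives the E-enone, which as its phenoxide in base does not close to a flavanone.

Step 12
Reactants: 16 (E)-3-[3-bromo-2,4-bis(methoxymethoxy)phenyl]-1-[2-hydroxy-5-(3-hydroxy-3-methylbutyl)-4,6-bis(methoxymethoxy)phenyl]prop-2-en-1-one
Product: 18 3-[3-bromo-2,4-bis(methoxymethoxy)phenyl]-6-(3-hydroxy-3-methylbutyl)-5,7-bis(methoxymethoxy)chromen-4-one, via dimethyl acetal 17 (not isolated)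
Conditions: Tl(NO3)3·3H2O (1.1 equiv), MeOH/HC(OMe)3 (3:1), rt; then pyridine (2 equiv), PPTS (0.2 equiv), 55 °C
Reagents that add atoms: none
Why: Oxidative 1,2-aryl migration of a 2'-hydroxychalcone followed by acid-catalysed acetal exchange; the closest known reaction type is the Tl(NO3)3-mediated conversion of 2'-hydroxychalcones into 3,3-dimethoxy-1,2-diarylpropan-1-ones and their cyclisation to isoflavones. Trivalent thallium and methanol add across the enone of 16 so that thallium is bonded to Cα and methoxide to the benzylic Cβ. Departure of monovalent thallium from Cα is assisted by ring B, whose C1' bridges both carbons as a phenonium ion stabilised by the ortho and para acetal oxygens; the bridge opens towards the methoxy-stabilised cation at Cβ, which methanol traps, giving racemic acetal 17 with the new C3–C1' bond. After the nitric acid set free has been buffered as pyridinium nitrate, warming with pyridinium p-toluenesulfonate (PPTS) ionises the acetal to an oxocarbenium ion, which the one free phenol of ring A attacks in a 6-exo-trig closure (O1–C2); loss of the second methanol across C2–C3 gives the chromen-4-one. No stereocentre remains, since the one in 17 is erased by this elimination, so no stereocontrol is needed. The step needs aryl migration to outrun plain solvent capture at Cα and aurone-type closure, which the donor-substituted ring B secures. It needs ring closure through a single oxygen, secured because the other ortho oxygen of ring A stays an acetal at pyridinium acidity, and it needs a substrate without a second oxidisable site, which is why C3' carries bromine instead of the prenyl alkene and why the oxidation is stopped as soon as 16 is consumed.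

Step 13
Reactants: 18 3-[3-bromo-2,4-bis(methoxymethoxy)phenyl]-6-(3-hydroxy-3-methylbutyl)-5,7-bis(methoxymethoxy)chromen-4-one; 19 tributyl(3-methylbut-2-enyl)stannane
Product: 20 3-[2,4-bis(methoxymethoxy)-3-(3-methylbut-2-enyl)phenyl]-6-(3-hydroxy-3-methylbutyl)-5,7-bis(methoxymethoxy)chromen-4-one
Conditions: Pd(PPh3)4 (10 mol %), DMF, 100 °C
Reagents that add atoms: none
Why: Stille coupling; oxidative addition of zerovalent palladium into the C3'–Br bond, transmetalation of the allylic stannane and reductive elimination at the less substituted terminus should give the linear prenyl arene, and acetals, chromone and tertiary alcohol are inert under these neutral conditions.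

Step 14
Reactants: 20 3-[2,4-bis(methoxymethoxy)-3-(3-methylbut-2-enyl)phenyl]-6-(3-hydroxy-3-methylbutyl)-5,7-bis(methoxymethoxy)chromen-4-one
Product: 21 3-[2,4-dihydroxy-3-(3-methylbut-2-enyl)phenyl]-5,7-dihydroxy-6-(3-hydroxy-3-methylbutyl)chromen-4-one (CNP0076924.0)
Conditions: conc. HCl (to ca. 1 M), MeOH, rt to 40 °C
Reagents that add atoms: none
Why: Acid-catalysed transacetalisation of the four aryl MOM ethers to methanol; the acetal oxocarbenium ions form far more easily than the tertiary carbocations from the alkene or the alcohol, so near room temperature the phenols should be released before chroman formation sets in.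

## Compound list

1 | phloroglucinol (benzene-1,3,5-triol) | Oc1cc(O)cc(O)c1 | starting material
2 | 5-(benzyloxy)benzene-1,3-diol | Oc1cc(O)cc(OCc2ccccc2)c1 | intermediate
3 | 1-(benzyloxy)-3,5-bis(methoxymethoxy)benzene | COCOc1cc(OCOC)cc(OCc2ccccc2)c1 | intermediate
4 | [4-(benzyloxy)-2,6-bis(methoxymethoxy)phenyl]lithium (formed in the flask) | [Li]c1c(OCOC)cc(OCc2ccccc2)cc1OCOC | intermediate
5 | 5-(benzyloxy)-2-iodo-1,3-bis(methoxymethoxy)benzene | COCOc1cc(OCc2ccccc2)cc(OCOC)c1I | intermediate
6 | 2-methylbut-3-yn-2-ol | CC(C)(O)C#C | starting material
7 | 4-[4-(benzyloxy)-2,6-bis(methoxymethoxy)phenyl]-2-methylbut-3-yn-2-ol | COCOc1cc(OCc2ccccc2)cc(OCOC)c1C#CC(C)(C)O | intermediate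
8 | 4-(3-hydroxy-3-methylbutyl)-3,5-bis(methoxymethoxy)phenol | COCOc1cc(O)cc(OCOC)c1CCC(C)(C)O | intermediate
9 | 2-hydroxy-5-(3-hydroxy-3-methylbutyl)-4,6-bis(methoxymethoxy)benzaldehyde | O=Cc1c(O)cc(OCOC)c(CCC(C)(C)O)c1OCOC | intermediate
10 | 2-(1-hydroxyethyl)-4-(3-hydroxy-3-methylbutyl)-3,5-bis(methoxymethoxy)phenol (racemic) | CC(O)c1c(O)cc(OCOC)c(CCC(C)(C)O)c1OCOC | intermediate
11 | 1-[2-hydroxy-5-(3-hydroxy-3-methylbutyl)-4,6-bis(methoxymethoxy)phenyl]ethanone | CC(=O)c1c(O)cc(OCOC)c(CCC(C)(C)O)c1OCOC | intermediate
12 | 2-bromoresorcinol (2-bromobenzene-1,3-diol) | Oc1cccc(O)c1Br | starting material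
13 | [(3-bromo-2,4-dihydroxyphenyl)methylidene]dimethylammonium chloride (formed in the flask) | C[N+](C)=Cc1ccc(O)c(Br)c1O.[Cl-] | intermediate
14 | 3-bromo-2,4-dihydroxybenzaldehyde | O=Cc1ccc(O)c(Br)c1O | intermediate
15 | 3-bromo-2,4-bis(methoxymethoxy)benzaldehyde | COCOc1ccc(C=O)c(OCOC)c1Br | intermediate
16 | (E)-3-[3-bromo-2,4-bis(methoxymethoxy)phenyl]-1-[2-hydroxy-5-(3-hydroxy-3-methylbutyl)-4,6-bis(methoxymethoxy)phenyl]prop-2-en-1-one | O=C(/C=C/c1ccc(OCOC)c(Br)c1OCOC)c1c(O)cc(OCOC)c(CCC(C)(C)O)c1OCOC | intermediate
17 | 2-[3-bromo-2,4-bis(methoxymethoxy)phenyl]-1-[2-hydroxy-5-(3-hydroxy-3-methylbutyl)-4,6-bis(methoxymethoxy)phenyl]-3,3-dimethoxypropan-1-one (racemic; formed in the flask) | COC(OC)C(C(=O)c1c(O)cc(OCOC)c(CCC(C)(C)O)c1OCOC)c1ccc(OCOC)c(Br)c1OCOC | intermediate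
18 | 3-[3-bromo-2,4-bis(methoxymethoxy)phenyl]-6-(3-hydroxy-3-methylbutyl)-5,7-bis(methoxymethoxy)chromen-4-one | COCOc1ccc(-c2coc3cc(OCOC)c(CCC(C)(C)O)c(OCOC)c3c2=O)c(OCOC)c1Br | intermediate
19 | tributyl(3-methylbut-2-enyl)stannane | CC(C)=CC[Sn](CCCC)(CCCC)CCCC | starting material
20 | 3-[2,4-bis(methoxymethoxy)-3-(3-methylbut-2-enyl)phenyl]-6-(3-hydroxy-3-methylbutyl)-5,7-bis(methoxymethoxy)chromen-4-one | COCOc1ccc(-c2coc3cc(OCOC)c(CCC(C)(C)O)c(OCOC)c3c2=O)c(OCOC)c1CC=C(C)C | intermediate
21 | 3-[2,4-dihydroxy-3-(3-methylbut-2-enyl)phenyl]-5,7-dihydroxy-6-(3-hydroxy-3-methylbutyl)chromen-4-one | CC(C)=CCc1c(O)ccc(-c2coc3cc(O)c(CCC(C)(C)O)c(O)c3c2=O)c1O | target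

## Step count and least certain steps

Total: 14 steps. Longest linear sequence: 12 steps (steps 1–8 and 11–14); steps 9 and 10 form the ring B branch.

**Step 12 (key step).**
- What may go wrong: the nitric acid released during the oxidation may strip acetal groups before it is buffered. The acetal ortho to the ketone on ring A is the most exposed, and once it is lost a second hydroxyl can close ring C, so that the chain ends up at C8 as well as at C6. Trivalent thallium may also oxidise the electron-rich phenolic ring A, or methanol may be captured at Cα without migration.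
- Fallback: it sets out from acetophenone 11 and 2-bromoresorcinol 12 and comes back at 20, replacing the rearrangement by a cross-coupling at C3. Heating 11 with N,N-dimethylformamide dimethyl acetal should give the enaminone (E)-3-(dimethylamino)-1-[2-hydroxy-5-(3-hydroxy-3-methylbutyl)-4,6-bis(methoxymethoxy)phenyl]prop-2-en-1-one F1. Iodine in CHCl3/pyridine should close ring C with loss of dimethylamine to 6-(3-hydroxy-3-methylbutyl)-3-iodo-5,7-bis(methoxymethoxy)chromen-4-one F2. For ring B, 12 is protected (NaH, MOMCl) as 2-bromo-1,3-bis(methoxymethoxy)benzene F3. Bromine–lithium exchange (n-BuLi, THF, −78 °C), transmetalation with CuBr·SMe2 and prenyl bromide give 1,3-bis(methoxymethoxy)-2-(3-methylbut-2-enyl)benzene F4. Ortho-lithiation beside an acetal oxygen (n-BuLi, TMEDA, THF, −78 to 0 °C) and quenching with 2-isopropoxy-4,4,5,5-tetramethyl-1,3,2-dioxaborolane give 2-[2,4-bis(methoxymethoxy)-3-(3-methylbut-2-enyl)phenyl]-4,4,5,5-tetramethyl-1,3,2-dioxaborolane F5. Suzuki–Miyaura coupling of F2 with F5 (PdCl2(dppf), K2CO3, dioxane/H2O, 80 °C) forms C3–C1' directly and gives 20, so the Stille step is bypassed as well.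

**Step 13.**
- What may go wrong: oxidative addition at a bromide between two ortho acetal oxygens is slow, which invites protodebromination and catalyst decay. Allylic transposition during transmetalation or reductive elimination would give the 1,1-dimethylallyl isomer.
- Fallback: it sets out from 18 and comes back at 20, building the prenyl group in two stages from a symmetric allyl donor. Suzuki–Miyaura coupling of 18 with allylboronic acid pinacol ester (Pd(OAc)2, SPhos, K3PO4, THF/H2O, 60 °C; the biarylphosphine is suited to hindered, electron-rich bromides) should give 6-(3-hydroxy-3-methylbutyl)-5,7-bis(methoxymethoxy)-3-[2,4-bis(methoxymethoxy)-3-(prop-2-enyl)phenyl]chromen-4-one F6. Cross-metathesis of F6 with 2-methylbut-2-ene (second-generation Grubbs catalyst, CH2Cl2, 40 °C) converts the allyl into the prenyl group and gives 20.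

**Step 14.**
- What may go wrong: acid may close a 2,2-dimethylchroman ring. The prenyl alkene is the more easily protonated of the two cation precursors and has hydroxyls at C2' and C4' beside it; the tertiary alcohol can ionise more slowly towards the C5 or C7 oxygen.
- Fallback: it sets out from 18 and comes back at 21, and changes the order so that acid never meets the alkene and the last step is basic. Methanolic HCl on 18 gives 3-(3-bromo-2,4-dihydroxyphenyl)-5,7-dihydroxy-6-(3-hydroxy-3-methylbutyl)chromen-4-one F7. Acetic anhydride (3.3 equiv) in pyridine at 0 °C to rt acetylates the three unchelated phenols and leaves the chelated C5 hydroxyl and the tertiary alcohol, giving 3-[2,4-bis(acetyloxy)-3-bromophenyl]-5-hydroxy-6-(3-hydroxy-3-methylbutyl)-4-oxochromen-7-yl acetate F8. Stille coupling of F8 with 19 (Pd(PPh3)4, DMF, 100 °C; the bromide is now flanked by ester instead of ether oxygens and should add to palladium more readily) gives 3-[2,4-bis(acetyloxy)-3-(3-methylbut-2-enyl)phenyl]-5-hydroxy-6-(3-hydroxy-3-methylbutyl)-4-oxochromen-7-yl acetate F9. Methanolysis of F9 (K2CO3, MeOH, 0 °C to rt) gives 21.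

**Step 3.**
- What may go wrong: metalation may lose regiocontrol, by lithiation beside the benzyloxy group or at the benzylic CH2 (followed by Wittig rearrangement), because the benzyl ether is itself a weak director with acidic protons.
- Fallback: it sets out from 3 and comes back at 8, exchanging the benzyl group for a bulky, non-directing silyl group. Hydrogenolysis of 3 (H2, Pd/C, EtOAc) gives 3,5-bis(methoxymethoxy)phenol F10. Silylation (i-Pr3SiCl, imidazole, DMF) gives [3,5-bis(methoxymethoxy)phenoxy]tri(propan-2-yl)silane F11, in which the positions beside the silyl ether are shielded. Lithiation (n-BuLi, THF, 0 °C) and iodine give [4-iodo-3,5-bis(methoxymethoxy)phenoxy]tri(propan-2-yl)silane F12. Sonogashira coupling with 6, as in step 4, gives 4-{2,6-bis(methoxymethoxy)-4-[tri(propan-2-yl)silyloxy]phenyl}-2-methylbut-3-yn-2-ol F13. Hydrogenation (H2, Pd/C, EtOAc) gives 4-{2,6-bis(methoxymethoxy)-4-[tri(propan-2-yl)silyloxy]phenyl}-2-methylbutan-2-ol F14. Bu4NF in THF removes the silyl group and gives 8.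

## Further compounds

F1 | step 12 | (E)-3-(dimethylamino)-1-[2-hydroxy-5-(3-hydroxy-3-methylbutyl)-4,6-bis(methoxymethoxy)phenyl]prop-2-en-1-one | CN(C)/C=C/C(=O)c1c(O)cc(OCOC)c(CCC(C)(C)O)c1OCOC
F2 | step 12 | 6-(3-hydroxy-3-methylbutyl)-3-iodo-5,7-bis(methoxymethoxy)chromen-4-one | COCOc1cc2occ(I)c(=O)c2c(OCOC)c1CCC(C)(C)O
F3 | step 12 | 2-bromo-1,3-bis(methoxymethoxy)benzene | COCOc1cccc(OCOC)c1Br
F4 | step 12 | 1,3-bis(methoxymethoxy)-2-(3-methylbut-2-enyl)benzene | COCOc1cccc(OCOC)c1CC=C(C)C
F5 | step 12 | 2-[2,4-bis(methoxymethoxy)-3-(3-methylbut-2-enyl)phenyl]-4,4,5,5-tetramethyl-1,3,2-dioxaborolane | COCOc1ccc(B2OC(C)(C)C(C)(C)O2)c(OCOC)c1CC=C(C)C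
F6 | step 13 | 6-(3-hydroxy-3-methylbutyl)-5,7-bis(methoxymethoxy)-3-[2,4-bis(methoxymethoxy)-3-(prop-2-enyl)phenyl]chromen-4-one | COCOc1ccc(-c2coc3cc(OCOC)c(CCC(C)(C)O)c(OCOC)c3c2=O)c(OCOC)c1CC=C
F7 | step 14 | 3-(3-bromo-2,4-dihydroxyphenyl)-5,7-dihydroxy-6-(3-hydroxy-3-methylbutyl)chromen-4-one | CC(C)(O)CCc1c(O)cc2occ(-c3ccc(O)c(Br)c3O)c(=O)c2c1O
F8 | step 14 | 3-[2,4-bis(acetyloxy)-3-bromophenyl]-5-hydroxy-6-(3-hydroxy-3-methylbutyl)-4-oxochromen-7-yl acetate | CC(=O)Oc1ccc(-c2coc3cc(OC(C)=O)c(CCC(C)(C)O)c(O)c3c2=O)c(OC(C)=O)c1Br
F9 | step 14 | 3-[2,4-bis(acetyloxy)-3-(3-methylbut-2-enyl)phenyl]-5-hydroxy-6-(3-hydroxy-3-methylbutyl)-4-oxochromen-7-yl acetate | CC(=O)Oc1ccc(-c2coc3cc(OC(C)=O)c(CCC(C)(C)O)c(O)c3c2=O)c(OC(C)=O)c1CC=C(C)C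
F10 | step 3 | 3,5-bis(methoxymethoxy)phenol | COCOc1cc(O)cc(OCOC)c1
F11 | step 3 | [3,5-bis(methoxymethoxy)phenoxy]tri(propan-2-yl)silane | COCOc1cc(OCOC)cc(O[Si](C(C)C)(C(C)C)C(C)C)c1
F12 | step 3 | [4-iodo-3,5-bis(methoxymethoxy)phenoxy]tri(propan-2-yl)silane | COCOc1cc(O[Si](C(C)C)(C(C)C)C(C)C)cc(OCOC)c1I
F13 | step 3 | 4-{2,6-bis(methoxymethoxy)-4-[tri(propan-2-yl)silyloxy]phenyl}-2-methylbut-3-yn-2-ol | COCOc1cc(O[Si](C(C)C)(C(C)C)C(C)C)cc(OCOC)c1C#CC(C)(C)O
F14 | step 3 | 4-{2,6-bis(methoxymethoxy)-4-[tri(propan-2-yl)silyloxy]phenyl}-2-methylbutan-2-ol | COCOc1cc(O[Si](C(C)C)(C(C)C)C(C)C)cc(OCOC)c1CCC(C)(C)O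
A1 | alternative 1 | 5-[2,4-bis(methoxymethoxy)-3-(3-methylbut-2-enyl)phenyl]-2-(2-diazoacetyl)pyran-4-one | [N-]=[N+]=CC(=O)c1cc(=O)c(-c2ccc(OCOC)c(CC=C(C)C)c2OCOC)co1
A2 | alternative 1 | {[5-(methoxymethoxy)-5-methylhex-1-yn-1-yl]oxy}tri(propan-2-yl)silane | COCOC(C)(C)CCC#CO[Si](C(C)C)(C(C)C)C(C)C
A3 | alternative 1 | 3-[2,4-bis(methoxymethoxy)-3-(3-methylbut-2-enyl)phenyl]-5-hydroxy-6-[3-(methoxymethoxy)-3-methylbutyl]-7-(triisopropylsilyloxy)chromen-4-one | COCOc1ccc(-c2coc3cc(O[Si](C(C)C)(C(C)C)C(C)C)c(CCC(C)(C)OCOC)c(O)c3c2=O)c(OCOC)c1CC=C(C)C
A4 | alternative 2 | 4-[3-(methoxymethoxy)-3-methylbutyl]-3,5-bis(methoxymethoxy)-2-(trimethylsilyl)phenyl trifluoromethanesulfonate | COCOc1cc(OS(=O)(=O)C(F)(F)F)c([Si](C)(C)C)c(OCOC)c1CCC(C)(C)OCOC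
A5 | alternative 2 | methyl 2-[2,4-bis(methoxymethoxy)-3-(3-methylbut-2-enyl)phenyl]-3-hydroxyprop-2-enoate (enol form of the α-formyl ester; enol geometry not fixed) | COC(=O)C(=CO)c1ccc(OCOC)c(CC=C(C)C)c1OCOC
A6 | alternative 2 | 3-[2,4-bis(methoxymethoxy)-3-(3-methylbut-2-enyl)phenyl]-6-[3-(methoxymethoxy)-3-methylbutyl]-5,7-bis(methoxymethoxy)chromen-4-one | COCOc1ccc(-c2coc3cc(OCOC)c(CCC(C)(C)OCOC)c(OCOC)c3c2=O)c(OCOC)c1CC=C(C)C
A7 | alternative 3 | (E)-1-diazo-4-{6-[3-(methoxymethoxy)-3-methylbutyl]-5,7-bis(methoxymethoxy)-4-oxochromen-3-yl}but-3-en-2-one | [N-]=[N+]=CC(=O)/C=C/c1coc2cc(OCOC)c(CCC(C)(C)OCOC)c(OCOC)c2c1=O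
A8 | alternative 3 | [(5-methylhex-4-en-1-yn-1-yl)oxy]tri(propan-2-yl)silane | CC(C)=CCC#CO[Si](C(C)C)(C(C)C)C(C)C
A9 | alternative 3 | 3-[2-hydroxy-3-(3-methylbut-2-enyl)-4-(triisopropylsilyloxy)phenyl]-6-[3-(methoxymethoxy)-3-methylbutyl]-5,7-bis(methoxymethoxy)chromen-4-one | CC(C)=CCc1c(O[Si](C(C)C)(C(C)C)C(C)C)ccc(-c2coc3cc(OCOC)c(CCC(C)(C)OCOC)c(OCOC)c3c2=O)c1O
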